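Late in Sunday's run the readings stopped climbing, and that run has the same recipe as the flask asked about.

| flask | left-handed substrate | right-handed substrate | reagent | free catalyst | impurity | temperature | remark | time |
|---|---|---|---|---|---|---|---|---|
| Sunday's | 12 mM | 12 mM | 24 mM | 60 µM | 77 µM | −20 °C | the very flask that is asked about, followed so far |  |
| Saturday's | 12 mM | 12 mM | 48 mM | 60 µM | 77 µM | −25 °C | run made earlier |  |
| flask | 12 mM | 12 mM | 24.0 mM | 60 µM | 77 µM | −20 °C |  | 3.0 d |

- Sunday's (time / h: left-handed product / %): 5.00: 5.6; 15.0: 8.1; 30.0: 13.6; 40.0: 13.7
- Saturday's (time / h: left-handed product / %): 2.00: 2.7; 5.00: 6.9; 10.0: 11.9; 15.0: 13.3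

(readings scatter by 1 percentage point)

- oak: at 3.0 d take out 90 % of the left-handed product then present, then wait 20 h
- cedar: at 3.0 d raise the temperature by 25 K, then wait 20 h
- maple: at 3.0 d add free catalyst, 100 % of the amount charged, then wait 20 h
- elm: at 3.0 d add reagent, 100 % of the amount charged, then wait 20 h
- birch: change nothing and wait 20 h more

- free catalyst is single-handed; left-handed substrate and right-handed substrate are mirror images of each other, charged as a racemate, each of them at the stated concentration
- removed left-handed product is counted in
- additions bring no volume worth counting

* left-handed product, in percent of the left-handed substrate and right-handed substrate together first charged, at 3.0 d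
* the option that brings most further left-handed product ("none" if no option brings more than 2 percentage points) (oak / cedar / maple / elm / birch / none)
* left-handed product present, with what was taken out counted in, in percent of the left-handed substrate and right-handed substrate together first charged, after cedar
* left-handed product present, with what was taken out counted in, in percent of the left-handed substrate and right-handed substrate together first charged, after maple

1. Sunday's left-handed product read 13.6 % at 30.0 h and 13.7 % at 40.0 h. That step of 0.1 percentage points was smaller than the scatter of 1 point.

2. The product then stood at 3.29 mM, less than the 12 mM of left-handed substrate charged. So I took the stop for lost catalyst, not for a used-up charge.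

3. I divided the rate of product formation by the rate of catalyst loss, and time dropped out. What remains is the turnover budget (turnover number), the left-handed product made by the stop per catalyst charged: as read, 54.8.

4. The budget gave me 13.7 % for now. Oak, cedar, elm and birch bring no catalyst, so I expected each to gain less than 2 points.

5. Maple brings a second charge, worth 14 points, which makes 27.4 %. But the wait of 20 h is shorter than the 30.0 h by which Sunday's readings had reached their stop, so I held this as a high figure.

6. Was one number enough? Saturday's last reading gives 53.2, but that run still rose 1.4 points in its last interval, more than the scatter. So I read it as a floor for Saturday's recipe, and I carried Sunday's budget to the flask.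

7. The forecast gave 14 % for now, maple as best, 14.2 % after cedar and 23.5 % after maple: “Fresh catalyst restarts the reaction.” Its maple figure lies below mine.

The flask gave 13.3 %, maple was best, cedar gave 13.3 % and maple 26.6 %, so the forecast held.

    free catalyst + left-handed substrate ⇌ catalyst intermediate A (K = 190 M⁻¹, k = 171 M⁻¹ min⁻¹, Ea = 36.0 kJ mol⁻¹, ΔH = −14.0 kJ mol⁻¹)
    free catalyst + right-handed substrate ⇌ catalyst intermediate B (K = 250 M⁻¹, k = 3700 M⁻¹ min⁻¹, Ea = 43.0 kJ mol⁻¹, ΔH = 24.0 kJ mol⁻¹)
    reagent + catalyst intermediate A → free catalyst + left-handed product (k = 29.4 M⁻¹ min⁻¹, Ea = 36.0 kJ mol⁻¹)
    reagent + catalyst intermediate B → free catalyst + right-handed product (k = 3.89 M⁻¹ min⁻¹, Ea = 58.0 kJ mol⁻¹)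
    free catalyst + impurity → spent catalyst (k = 345 M⁻¹ min⁻¹, Ea = 48.0 kJ mol⁻¹)
    2 free catalyst ⇌ resting dimer, settled at all times (K = 3.00 × 10⁵ M⁻¹, ΔH = −31.0 kJ mol⁻¹)
    (constants at −20 °C)

The budget came to 53.2 for the flask's first charge and 53.2 for maple's second. The flask run at 5 °C stopped at 5.81 %, a budget of 23.3, lower than mine. In the flask, left-handed product reached 6.73 % by 7.20 h while spent catalyst reached 63.5 % of the catalyst charged. By 72.0 h spent catalyst stood at 99.8 %, free catalyst at 0.0391 %, and impurity at 22 % of its charge.

The numbers in the tables were computed on assumed constants; scatter was added.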